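## Plan

- **Retrosynthetic cuts.** First the two Ar–CHO bonds. Then, in one operation, the tertiary C–O(aryl) bond and the cyclohexane bond between the ring-fusion CH and the neighbouring cyclopropane CH. Then the benzylic CH–C(quaternary) bond. Last, the cyclopentanone (aldol, allyl) and the acyl C–C bond of a 2-acetylcyclopentanone.
- **Forward order.** The cyclopropane comes from carene. A Claisen closure gives a five-membered ring (bicyclo[3.1.0]hexane). Allylation and aldol condensation build a spiro-cyclopentanone, and the aryl unit is joined through an o-quinone methide. One cationic event then enlarges the five-membered ring to the cyclohexane and closes the oxepane bridge. The formyl groups come last.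
- **Enabling feature.** In the cyclohexane the O-bearing ring-fusion carbon is bonded to the ring-fusion CH, which carries the cyclopropane carbon and sits next to the methyl-bearing quaternary carbon of the cyclopentane. Moving the cyclopropane carbon back by one atom gives a 6,6-dimethylbicyclo[3.1.0]hexane spiro-fused to a cyclopentanol. The carbinol carbon of that cyclopentanol is the same carbonyl that serves to build the quaternary carbon.
- **Stereochemistry.** The two cyclopropane CH centres come from (+)-3-carene. The spiro carbon and the ring CH(CH3) are set by attack anti to the CMe2 bridge. The quaternary and benzylic carbons are set in the Michael step, and the carbinol by hydride attack anti to the aryl-bearing arm. The ring-fusion CH and the ether carbon arise by double inversion in the key step.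

Key step: step 13

Assumption: the 2-acyl ketone 3 is written in its diketo form, although it should exist largely as the enol.

## Route

**Step 1**
Reactants: 1 (+)-3-carene
Product: 2 methyl 2-[(1R,3S)-2,2-dimethyl-3-(2-oxopropyl)cyclopropyl]acetate
Conditions: O3, NaOH, MeOH–CH2Cl2, −78 °C
Reagents that add atoms: ozone [O-][O+]=O; methanol CO
Why: Ozonolysis of the only C=C in basic methanol should give the methyl ketone and, by base-induced dehydration of the methoxy hydroperoxide at the CH terminus, the methyl ester directly, while both cyclopropane stereocentres of carene are carried over untouched.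

**Step 2**
Reactants: 2 methyl 2-[(1R,3S)-2,2-dimethyl-3-(2-oxopropyl)cyclopropyl]acetate
Product: 3 2-acetyl-6,6-dimethylbicyclo[3.1.0]hexan-3-one
Conditions: KOt-Bu, THF, 0 °C; then aq. HCl
Reagents that add atoms: none
Why: In an intramolecular Claisen (Dieckmann-type) condensation the internal ketone enolate closes the five-membered ring on the ester (5-exo-trig), the stabilised β-diketonate pulls the reaction forward, and the new α-centre is enolised and so carries no lasting stereochemistry.

**Step 3**
Reactants: 3 2-acetyl-6,6-dimethylbicyclo[3.1.0]hexan-3-one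
Product: 4 2-acetyl-2-allyl-6,6-dimethylbicyclo[3.1.0]hexan-3-one (allyl anti, acetyl syn to the CMe2 bridge)
Conditions: allyl methyl carbonate, Pd(PPh3)4 (cat.), THF, rt
Reagents that add atoms: allyl methyl carbonate C=CCOC(=O)OC
Why: Tsuji–Trost allylation of the soft β-diketonate should give C-allylation, and the π-allyl electrophile can reach C-2 only from the face anti to the CMe2 bridge, which sets the quaternary (later spiro) carbon.

**Step 4**
Reactants: 4 2-acetyl-2-allyl-6,6-dimethylbicyclo[3.1.0]hexan-3-one
Product: 5 2-(2-acetyl-6,6-dimethyl-3-oxobicyclo[3.1.0]hexan-2-yl)acetaldehyde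
Conditions: O3, CH2Cl2, −78 °C; Me2S
Reagents that add atoms: ozone [O-][O+]=O
Why: Ozonolysis with reductive work-up cleaves the only alkene to the aldehyde under neutral conditions that leave the non-enolisable 1,3-diketone intact.

**Step 5**
Reactants: 5 2-(2-acetyl-6,6-dimethyl-3-oxobicyclo[3.1.0]hexan-2-yl)acetaldehyde
Product: 6 6,6-dimethylspiro[bicyclo[3.1.0]hexane-2,1'-cyclopent-3'-ene]-2',3-dione
Conditions: piperidine, AcOH, toluene, 80 °C
Reagents that add atoms: none
Why: Intramolecular aldol condensation (5-enolexo) of the acetyl CH3 on the aldehyde gives the cyclopentenone, since the competing aldol from C-4 leads to a bridged ketol that cannot dehydrate and reverts, and the buffered amine conditions spare the 2,2-disubstituted 1,3-diketone from retro-Claisen cleavage.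

**Step 6**
Reactants: 6 6,6-dimethylspiro[bicyclo[3.1.0]hexane-2,1'-cyclopent-3'-ene]-2',3-dione
Product: 7 6,6-dimethyl-3-methylidenespiro[bicyclo[3.1.0]hexane-2,1'-cyclopent-3'-en]-2'-one
Conditions: Ph3PCH3Br, KOt-Bu (1.1 equiv each), THF, 0 °C
Reagents that add atoms: methyltriphenylphosphonium bromide C[P+](c1ccccc1)(c1ccccc1)c1ccccc1.[Br-]
Why: Wittig methylenation with one equivalent of ylide should select the saturated cyclopentanone carbonyl over the less electrophilic conjugated enone carbonyl.

**Step 7**
Reactants: 7 6,6-dimethyl-3-methylidenespiro[bicyclo[3.1.0]hexane-2,1'-cyclopent-3'-en]-2'-one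
Product: 8 3,6,6-trimethylspiro[bicyclo[3.1.0]hexane-2,1'-cyclopentan]-2'-one (3-CH3 syn to the CMe2 bridge)
Conditions: H2 (1 atm), Pd/C, EtOAc, rt
Reagents that add atoms: none
Why: Heterogeneous hydrogenation saturates the enone C=C and adds hydrogen to the exocyclic methylene from the face anti to the CMe2 bridge (as in the hydrogenation of 3-carene to cis-carane), which places the new methyl group syn to the bridge.

**Step 8**
Reactants: 8 3,6,6-trimethylspiro[bicyclo[3.1.0]hexane-2,1'-cyclopentan]-2'-one
Product: 10 3,3',6,6-tetramethylspiro[bicyclo[3.1.0]hexane-2,1'-cyclopentan]-2'-one, via lithium enolate 9 (not isolated)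
Conditions: LDA, THF, −78 °C; MeI, −78 °C → 0 °C
Reagents that add atoms: iodomethane CI
Why: In this enolate alkylation the ketone has a single enolisable position, so methylation is regiospecific, and the configuration of the new CH(CH3) centre does not matter because it is planarised again in step 11.

**Step 9**
Reactants: 11 2,4,6-trihydroxybenzaldehyde
Product: 12 2,4-bis(benzyloxy)-6-hydroxybenzaldehyde
Conditions: BnBr (2 equiv), K2CO3, DMF, rt
Reagents that add atoms: benzyl bromide BrCc1ccccc1
Why: In this Williamson etherification the hydroxyl group that is hydrogen-bonded to the formyl group is the least nucleophilic and should remain free when two equivalents of halide are used.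

**Step 10**
Reactants: 12 2,4-bis(benzyloxy)-6-hydroxybenzaldehyde
Product: 13 3,5-bis(benzyloxy)-2-formylphenyl tert-butyl carbonate
Conditions: Boc2O, i-Pr2NEt, DMAP (cat.), CH2Cl2, rt
Reagents that add atoms: di-tert-butyl dicarbonate CC(C)(C)OC(=O)OC(=O)OC(C)(C)C
Why: DMAP-catalysed O-acylation of the remaining phenol installs the carbonate that later migrates and leaves to unmask the o-quinone methide.

**Step 11**
Reactants: 10 3,3',6,6-tetramethylspiro[bicyclo[3.1.0]hexane-2,1'-cyclopentan]-2'-one; 13 3,5-bis(benzyloxy)-2-formylphenyl tert-butyl carbonate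
Product: 17 3'-{1-[2,4-bis(benzyloxy)-6-(tert-butyldimethylsilyloxy)phenyl]-3-methylbutyl}-3,3',6,6-tetramethylspiro[bicyclo[3.1.0]hexane-2,1'-cyclopentan]-2'-one, via potassium enolate 14 (not isolated), via o-quinone methide 15 (not isolated), via potassium phenoxide 16 (not isolated)
Conditions: 10, KHMDS, THF, −78 → 0 °C; 13, i-BuMgBr, THF, −78 °C; combine, −78 °C → rt; TBSCl, rt
Reagents that add atoms: isobutylmagnesium bromide CC(C)C[Mg]Br; tert-butyldimethylsilyl chloride CC(C)(C)[Si](C)(C)Cl
Why: Grignard addition to the aldehyde triggers carbonate migration and 1,4-elimination to the (E)-o-quinone methide, to which the only possible enolate adds in a Michael reaction from the cyclopentanone face syn to the CH(CH3) arm and anti to the cyclopropane arm of the spiro ring (sets the quaternary carbon), a closed metal-bridged endo transition state places isobutyl cis to the ring methyl group (sets the benzylic carbon), and the phenoxide is silylated in the same flask.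

**Step 12**
Reactants: 17 silyl ether ketone
Product: 18 the corresponding 2'-alcohol (OH cis to the CH(i-Bu)Ar group)
Conditions: LiAlH4, THF, 0 °C
Reagents that add atoms: none
Why: In this hydride reduction LiAlH4 is small enough for the doubly neopentylic ketone and should attack anti to the large CH(i-Bu)Ar group, which gives the alcohol cis to that group and therefore anti-periplanar to the bond from the spiro carbon to the cyclopropane carbon.

**Step 13**
Reactants: 18 spiro alcohol
Product: 20 bis(benzyl ether) of the deformyl target (oxa-bridged 5-6-3 tricycle), via triflate 19 (not isolated)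
Conditions: Tf2O, 2,6-di-tert-butyl-4-methylpyridine, CH2Cl2, −78 → 0 °C
Reagents that add atoms: none
Why: Proposed new method: the triflate sits on a carbon flanked by two quaternary carbons, so substitution and β-elimination are shut off and ionisation can proceed only with σ-assistance from a bond anti to C–OTf, and of the two such bonds (spiro-C–cyclopropane-C and C–CH3) the cyclopropane carbon should bridge far better (Walsh orbitals, like a vinyl or aryl group), its 1,2-shift also relieving the compression between the carbinol carbon and the syn methyl of the CMe2 bridge. The closest known reaction types are the Wagner–Meerwein ring enlargement of spiro[4.4]nonan-1-yl sulfonates to hydrindanes, the C-nor-D-homo rearrangement of steroidal 12β-sulfonates and the cyclisation of hydroxyaryl-substituted tertiary cations to cyclic aryl ethers. The six-membered carbocycle is not closed but enlarged (5→6) by this shift, while the seven-membered oxepane ring (the bridge of the oxabicyclo[4.2.1] core) is closed by SN1-type capture of the tertiary cation by the silyl ether oxygen, which is held 1,3-cis over the cyclopentane face, after which triflate takes up the silyl group. Both termini are inverted: the cyclopropane carbon enters the carbinol carbon anti to triflate (sets the ring-fusion CH), the oxygen enters the former spiro carbon anti to the departing C–C bond (sets the ether carbon), and the migrating carbon keeps its configuration. The step needs cyclopropyl shift over methyl shift and O-capture over 1,2-hydride shifts to the cation; the first should be secured by migratory aptitude and strain relief, the second by the proximity of the nucleophile and by cold, buffered, non-equilibrating conditions.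

**Step 14**
Reactants: 20 bis(benzyl ether) of the deformyl target
Product: 21 deformyl target (free resorcinol-type diol)
Conditions: H2 (1 atm), Pd/C, EtOAc–MeOH, rt
Reagents that add atoms: none
Why: Hydrogenolysis removes both benzyl aryl ethers, while the unconjugated cyclopropane and the tertiary alkyl aryl ether (neither allylic nor benzylic at the alkyl carbon) should survive, and no stereocentre is touched.

**Step 15**
Reactants: 21 deformyl target
Product: 23 CNP0202714.1 (target), via bis(iminium) dichloride 22 (not isolated)
Conditions: POCl3, DMF, EtOAc, 0 °C → rt; then H2O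
Reagents that add atoms: N,N-dimethylformamide CN(C)C=O; water O
Why: Double Vilsmeier–Haack formylation can occur only at the two free positions of the phloroglucinol-type ring, both ortho or para to oxygen, and hydrolysis of the bis(iminium) salt gives the dialdehyde without affecting any stereocentre.

## Compound list

1 | (+)-3-carene, (1S,6R)-3,7,7-trimethylbicyclo[4.1.0]hept-3-ene | CC1=CC[C@@H]2[C@H](C1)C2(C)C | starting material
2 | methyl 2-[(1R,3S)-2,2-dimethyl-3-(2-oxopropyl)cyclopropyl]acetate (cis) | CC(=O)C[C@H]1[C@@H](CC(=O)OC)C1(C)C | intermediate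
3 | 2-acetyl-6,6-dimethylbicyclo[3.1.0]hexan-3-one (diketo form, acetyl anti to the CMe2 bridge) | CC(=O)[C@@H]1C(=O)C[C@@H]2[C@H]1C2(C)C | intermediate
4 | 2-acetyl-2-allyl-6,6-dimethylbicyclo[3.1.0]hexan-3-one (allyl anti, acetyl syn to the bridge) | CC(=O)[C@@]1(CC=C)C(=O)C[C@@H]2[C@H]1C2(C)C | intermediate
5 | 2-(2-acetyl-6,6-dimethyl-3-oxobicyclo[3.1.0]hexan-2-yl)acetaldehyde | CC(=O)[C@@]1(CC=O)C(=O)C[C@@H]2[C@H]1C2(C)C | intermediate
6 | 6,6-dimethylspiro[bicyclo[3.1.0]hexane-2,1'-cyclopent-3'-ene]-2',3-dione (C-2' syn to the bridge) | O=C1C=CC[C@@]12C(=O)C[C@@H]3[C@H]2C3(C)C | intermediate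
7 | 6,6-dimethyl-3-methylidenespiro[bicyclo[3.1.0]hexane-2,1'-cyclopent-3'-en]-2'-one | O=C1C=CC[C@@]12C(=C)C[C@@H]3[C@H]2C3(C)C | intermediate
8 | 3,6,6-trimethylspiro[bicyclo[3.1.0]hexane-2,1'-cyclopentan]-2'-one (3-CH3 syn to the bridge) | O=C1CCC[C@@]12[C@@H](C)C[C@@H]3[C@H]2C3(C)C | intermediate
9 | lithium enolate of 8 | [Li+].[O-]C1=CCC[C@@]12[C@@H](C)C[C@@H]3[C@H]2C3(C)C | intermediate
10 | 3,3',6,6-tetramethylspiro[bicyclo[3.1.0]hexane-2,1'-cyclopentan]-2'-one | O=C1[C@@H](C)CC[C@@]12[C@@H](C)C[C@@H]3[C@H]2C3(C)C | intermediate
11 | 2,4,6-trihydroxybenzaldehyde | O=Cc1c(O)cc(O)cc1O | starting material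
12 | 2,4-bis(benzyloxy)-6-hydroxybenzaldehyde | O=Cc1c(O)cc(OCc2ccccc2)cc1OCc1ccccc1 | intermediate
13 | 3,5-bis(benzyloxy)-2-formylphenyl tert-butyl carbonate | CC(C)(C)OC(=O)Oc1cc(OCc2ccccc2)cc(OCc2ccccc2)c1C=O | intermediate
14 | potassium enolate of 10 | [K+].[O-]C1=C(C)CC[C@@]12[C@@H](C)C[C@@H]3[C@H]2C3(C)C | intermediate
15 | (E)-3,5-bis(benzyloxy)-6-(3-methylbutylidene)cyclohexa-2,4-dien-1-one (o-quinone methide) | CC(C)C/C=C1/C(=O)C=C(OCc2ccccc2)C=C1OCc1ccccc1 | intermediate
16 | potassium phenoxide of the Michael adduct | CC(C)C[C@@H](c1c([O-])cc(OCc2ccccc2)cc1OCc1ccccc1)[C@@]3(C)CC[C@]4(C3=O)[C@@H](C)C[C@@H]5[C@H]4C5(C)C.[K+] | intermediate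
17 | silyl ether ketone (Michael adduct, ArOTBS) | CC(C)C[C@@H](c1c(O[Si](C)(C)C(C)(C)C)cc(OCc2ccccc2)cc1OCc1ccccc1)[C@@]3(C)CC[C@]4(C3=O)[C@@H](C)C[C@@H]5[C@H]4C5(C)C | intermediate
18 | spiro alcohol (OH cis to CH(i-Bu)Ar) | CC(C)C[C@@H](c1c(O[Si](C)(C)C(C)(C)C)cc(OCc2ccccc2)cc1OCc1ccccc1)[C@@]3(C)CC[C@]4([C@H]3O)[C@@H](C)C[C@@H]5[C@H]4C5(C)C | intermediate
19 | triflate of 18 | CC(C)C[C@@H](c1c(O[Si](C)(C)C(C)(C)C)cc(OCc2ccccc2)cc1OCc1ccccc1)[C@@]3(C)CC[C@]4([C@H]3OS(=O)(=O)C(F)(F)F)[C@@H](C)C[C@@H]5[C@H]4C5(C)C | intermediate
20 | bis(benzyl ether) of the deformyl target | CC(C)C[C@H]1c2c(OCc3ccccc3)cc(OCc3ccccc3)cc2O[C@]23CC[C@@]1(C)[C@H]2[C@H]1[C@@H](C[C@@H]3C)C1(C)C | intermediate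
21 | deformyl target (diol) | CC(C)C[C@H]1c2c(O)cc(O)cc2O[C@]23CC[C@@]1(C)[C@H]2[C@H]1[C@@H](C[C@@H]3C)C1(C)C | intermediate
22 | bis(iminium) dichloride | CC(C)C[C@H]1c2c(O)c(C=[N+](C)C)c(O)c(C=[N+](C)C)c2O[C@]23CC[C@@]1(C)[C@H]2[C@H]1[C@@H](C[C@@H]3C)C1(C)C.[Cl-].[Cl-] | intermediate
23 | CNP0202714.1 | CC(C)C[C@H]1c2c(O)c(C=O)c(O)c(C=O)c2O[C@]23CC[C@@]1(C)[C@H]2[C@H]1[C@@H](C[C@@H]3C)C1(C)C | target

## Step count

- Total step count: 15.
- Longest linear sequence: 13 steps (steps 1–8 and 11–15).

## Steps most likely to fail

**Step 13.**
- *What may go wrong:* Ionisation may be followed by shift of the neighbouring methyl group. Alternatively, after the ring enlargement, hydride shifts to the cation may lead to opening of the cyclopropane instead of ether closure.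
- *Fallback (from 18 back to 20):* the event is divided into known operations. The alcohol is converted with MsCl and Et3N into the mesylate F1. Buffered solvolysis (2,6-lutidine, CF3CH2OH, warm) should effect the Wagner–Meerwein ring enlargement with loss of the most accessible proton, giving the ring-enlarged cyclopentene silyl ether F2. Fluoride then liberates the alkenyl phenol F3. A cobalt(salen)/silane/N-fluoropyridinium Markovnikov hydroalkoxylation (hydrogen-atom transfer to the CH end of the trisubstituted alkene) closes the tertiary aryl ether to 20.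

**Step 11.**
- *What may go wrong:* C–C bond formation at the tetrasubstituted enolate carbon may be outrun by self-condensation of the o-quinone methide or by proton transfer. Facial selectivity at the benzylic carbon may also be poor.
- *Fallback (from 10 and 12 back to 17):* the anionic Michael addition is replaced by a pericyclic union. Ketone 10 is converted (KHMDS, TMSCl) into the trimethylsilyl enol ether F4. Aldehyde 12 is treated with two equivalents of i-BuMgBr to give the o-hydroxybenzyl alcohol F5. Heating the two in toluene should generate the o-quinone methide by loss of water and lead, by inverse-demand hetero-Diels–Alder reaction (siloxy group endo), to the chroman silyl ketal F6. Fluoride opens F6 to the keto phenoxide, which is silylated with TBSCl to 17.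

**Step 6.**
- *What may go wrong:* Chemoselectivity between the two hindered carbonyl groups may be lost, or the ylide may enolise the ketone.
- *Fallback (from 6 back to 8):* the weakly basic reagent MeCeCl2 adds to the saturated ketone from the face anti to the bridge to give the tertiary alcohol F7. Mild acid-catalysed dehydration gives the trisubstituted alkene F8. Hydrogenation from the face anti to the bridge saturates both C=C bonds and leads to 8.

## Further compounds

F1 | step 13 | mesylate of 18 | CC(C)C[C@@H](c1c(O[Si](C)(C)C(C)(C)C)cc(OCc2ccccc2)cc1OCc1ccccc1)[C@@]3(C)CC[C@]4([C@H]3OS(C)(=O)=O)[C@@H](C)C[C@@H]5[C@H]4C5(C)C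
F2 | step 13 | ring-enlarged cyclopentene silyl ether | CC(C)C[C@@H](c1c(O[Si](C)(C)C(C)(C)C)cc(OCc2ccccc2)cc1OCc1ccccc1)[C@@]3(C)CC=C4[C@@H](C)C[C@@H]5[C@@H](C5(C)C)[C@H]34
F3 | step 13 | alkenyl phenol | CC(C)C[C@@H](c1c(O)cc(OCc2ccccc2)cc1OCc1ccccc1)[C@@]3(C)CC=C4[C@@H](C)C[C@@H]5[C@@H](C5(C)C)[C@H]34
F4 | step 11 | trimethylsilyl enol ether of 10 | C[Si](C)(C)OC1=C(C)CC[C@@]12[C@@H](C)C[C@@H]3[C@H]2C3(C)C
F5 | step 11 | 3,5-bis(benzyloxy)-2-(1-hydroxy-3-methylbutyl)phenol (racemic) | CC(C)CC(O)c1c(O)cc(OCc2ccccc2)cc1OCc1ccccc1
F6 | step 11 | chroman silyl ketal | CC(C)C[C@H]1c2c(OCc3ccccc3)cc(OCc3ccccc3)cc2O[C@@]2(O[Si](C)(C)C)[C@]1(C)CC[C@@]23[C@@H](C)C[C@@H]4[C@H]3C4(C)C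
F7 | step 6 | tertiary alcohol (CH3 anti, OH syn to the bridge) | O=C1C=CC[C@@]12[C@@](C)(O)C[C@@H]3[C@H]2C3(C)C
F8 | step 6 | trisubstituted alkene | O=C1C=CC[C@@]12C(C)=C[C@@H]3[C@H]2C3(C)C
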